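Start with the easy step: take the last reading of each run and write the starting material left as a depth, the natural logarithm of charge over remainder. A pseudo-first-order loss, with partner and catalyst steady, gives a depth that grows in step with time and rate.

common to all: starting material 0.010 M

| charge | coupling partner | second substrate | protic impurity | catalyst | added ligand | remark | time |
|---|---|---|---|---|---|---|---|
| spring | 0.029 M | 10 mM | 2 mM | 1 mM | 0.67 mM | run made earlier |  |
| midnight | 0.039 M | 10 mM | 2 mM | 1 mM | 0.67 mM | run made earlier |  |
| noon | 0.040 M | 10 mM | 2 mM | 1 mM | 0.67 mM | run made earlier |  |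
| autumn | 0.025 M | 10 mM | 2 mM | 1 mM | 1.1 mM | run made earlier |  |
| larch | 0.0500 M | 10.0 mM | 2.00 mM | 1.0 mM | 1.0 mM |  | 20 h |
| maple | 0.0250 M | 10.0 mM | 2.00 mM | 1.0 mM | 0.67 mM |  | 20 h |

| run | time / h | target / % | starting material / % |
|---|---|---|---|
| spring | 4.00 | 43 | 56 |
| spring | 8.00 | 57 | 41 |
| spring | 12.0 | 64 | 38 |
| spring | 15.0 | 69 | 29 |
| spring | 20.0 | 73 | 27 |
| midnight | 2.00 | 36 | 61 |
| midnight | 5.00 | 60 | 40 |
| midnight | 10.0 | 75 | 25 |
| midnight | 15.0 | 79 | 17 |
| midnight | 20.0 | 86 | 13 |
| noon | 2.00 | 35 | 64 |
| noon | 5.00 | 61 | 41 |
| noon | 10.0 | 80 | 20 |
| noon | 15.0 | 84 | 14 |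
| noon | 20.0 | 90 | 11 |
| autumn | 2.00 | 20 | 77 |
| autumn | 5.00 | 39 | 62 |
| autumn | 10.0 | 52 | 48 |
| autumn | 15.0 | 59 | 39 |
| autumn | 20.0 | 63 | 37 |

(standard deviation of a reading: 1.5 percentage points)

- the numbers in the tables scatter by 1.5 percentage points (one standard deviation)
- on the list of suspects stand: coupling partner <-> dormant form; second substrate + coupling partner + catalyst -> catalyst + second product; catalyst + added ligand <-> idle complex; starting material + coupling partner + catalyst -> catalyst + target; coupling partner + protic impurity -> quenched reagent

- which one finishes higher in amount of target, in percent of the starting material charged ("neither" within 2 percentage points) (larch / maple / neither)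
- amount of target at the end, in percent of the starting material charged, larch
- amount of target at the end, in percent of the starting material charged, maple

Now something looks wrong. The spring run has [coupling partner] of 0.029 M against 0.010 M of starting material and reaches a depth of 1.31. The noon run has 1.38 times that [coupling partner] but reaches 2.21, which is 1.69 times as deep.

Depth climbs faster than charge, so the first part of the charge seems to buy nothing. You can freeze this as a straight line: between these two runs, each unit of charge adds 0.0816 mM⁻¹ of depth. Followed back from spring, the line reaches zero depth at 13.0 mM. Call this the dead charge: the partner that, on this line, buys no depth at the last reading, at these charges of second substrate, impurity, catalyst and ligand. It is read from two readings, so it carries their scatter.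

My own reckoning puts maple 12.0 mM above the dead charge, a depth of 0.983 and 62.6 % target. The same line gives larch 95.1 %, before any trim for its extra ligand.

The forecast names larch, with 94 % for larch and 65 % for maple, the maple figure standing higher than mine. It reads the runs as showing that “the runs stall when partner is short”.

The flasks give larch as the higher: larch 93.4 %, maple 65.7 %.

    coupling partner ⇌ dormant form (K = 11.0, k = 1.10 × 10⁻⁵ s⁻¹)
    second substrate + coupling partner + catalyst → catalyst + second product (k = 3.70 M⁻² s⁻¹)
    catalyst + added ligand ⇌ idle complex, settled at all times (K = 550 M⁻¹)
    starting material + coupling partner + catalyst → catalyst + target (k = 2.40 M⁻² s⁻¹)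
    coupling partner + protic impurity → quenched reagent (k = 0.0110 M⁻¹ s⁻¹)

Maple's remainder of 34.3 % puts its own dead charge at 11.9 mM. A neighbour flask, maple with 5.00 mM of impurity, adds 3.00 mM to that, so you expect 56.2 % target, and it gives 59.1 %, which is 2.9 percentage points higher. The partner charge is the largest single effect between larch and maple: larch cut to maple's charge finishes at 63.4 %, and larch at 42.5 mM has already moved by 5 points.

The earlier runs and the new flask are calculated for substances that don't exist; the scatter is artificial.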